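A small charge of substrate shows what a larger one shows: at 2.00 min the teal, green and red runs read 30.9%, 31.0% and 31.1% of intermediate, so in percent of the charge they lie on one curve within the scatter.

in all of them: catalyst 0.98 mM
- teal: substrate 0.10 M; run made earlier
- green: substrate 0.14 M; run made earlier
- red: substrate 0.22 M; run made earlier
- alpha: substrate 0.10 M; a closed flask charged with all of it at once and left for 5.0 min; time 5.0 min
- beta: substrate 0.10 M (fed, over 5.00 min); all but substrate at the start; substrate goes in evenly over 5.00 min, the run ends at 5.0 min; time 5.0 min
- zeta: substrate 0.10 M; one stirred flow tank at steady state, fed with the mixture as stated, mean residence time 5.0 min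

| run | time / min | intermediate / % | target / % |
|---|---|---|---|
| teal | 0.250 | 6.0 | 0.6 |
| teal | 0.333 | 7.6 | 0 |
| teal | 0.500 | 11.4 | 0.7 |
| teal | 0.833 | 17.9 | 0 |
| teal | 1.33 | 24.2 | 1.5 |
| teal | 2.00 | 30.9 | 2.6 |
| teal | 3.00 | 36.5 | 4.6 |
| green | 0.250 | 5.9 | 0.2 |
| green | 0.833 | 17.5 | 0.5 |
| green | 1.33 | 24.4 | 1.0 |
| green | 2.00 | 31.0 | 3.4 |
| green | 3.00 | 37.3 | 5.8 |
| green | 4.00 | 39.7 | 8.2 |
| green | 5.00 | 40.7 | 10.2 |
| red | 0.667 | 15.3 | 0 |
| red | 1.33 | 23.7 | 0.8 |
| red | 2.00 | 31.1 | 3.7 |
| red | 3.00 | 36.3 | 5.3 |
| red | 4.00 | 40.1 | 7.4 |
| red | 5.00 | 40.6 | 11.5 |

(standard deviation of a reading: 0.5 percentage points)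

- the stated concentrations are those of everything mixed, before any reaction; amounts are the same in each set-up
- steps under discussion: substrate <-> dormant form; catalyst + intermediate -> catalyst + target; substrate -> intermediate
- the feed brings no volume worth counting
- the earlier runs were made in a closed, stirred flask

- the set-up with the highest amount of intermediate at the outlet or at the end, in percent of the substrate put in ("none" if the first two lie within 2 percentage points) (alpha / beta / zeta / none)
- amount of intermediate at the outlet or at the end, in percent of the substrate put in, alpha
- amount of intermediate at the outlet or at the end, in percent of the substrate put in, beta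
- amount of intermediate at the outlet or at the end, in percent of the substrate put in, zeta

The first rung of the ladder is the making of intermediate: in the teal run, intermediate plus target starts at 0.242 min⁻¹ of the charge, a time scale of 4.13 min. The next rung is read from the fraction left. In the last minute of the green run that sum gains 0.0300 min⁻¹, less than at the start. Taking the rate to follow free substrate, this reading, which carries the scatter of the green run, puts about 12.4% of the charge as free in that minute, while 49.1% remains unformed at 5.00 min, so this reckoning leaves about 36.7% of the green charge as dormant form.

The last rung is the catalyst. The green intermediate curve averages 29.9% over that time. Dividing the target made by the time-integral of intermediate gives the loss constant κ, pseudo-first-order at 0.98 mM of catalyst, which reads 0.0683 min⁻¹. Its time scale, 14.6 min, is longer than that of the making and than the run, and intermediate of age a survives as exp(−κa). For alpha the green curve reads 40.7% at its end. Each slice fed evenly into beta ages from its own entry, so this reckoning puts beta at the mean, 29.9%.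

The forecast gives 40.8% for alpha, 29.7% for beta, a little lower than this reckoning, and 30.4% for zeta, and names alpha as best; its ground: “substrate is being lost quickly to the dormant form, which returns slowly”.

The flask gives 40.7% for alpha, 30.0% for beta and 30.8% for zeta, so alpha leads.

    substrate ⇌ dormant form (K = 2.80, k = 0.00415 s⁻¹)
    catalyst + intermediate → catalyst + target (k = 1.19 M⁻¹ s⁻¹)
    substrate → intermediate (k = 0.00442 s⁻¹)

In beta the median time of making is 3.20 min, so the median intermediate at 5.0 min has age 1.80 min, shorter than its half-life against catalyst, 9.9 min. Then exp(−κa) keeps 88.4%, and beta holds 87.7% of intermediate plus target as intermediate. The same flask with 3.90 mM of catalyst has κ of 0.272 min⁻¹, and its 38.6% of substrate and 27.2% of dormant form leave 34.2% formed. That reckons to 21.0% of intermediate, and that neighbouring flask holds 21.2%.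

(The earlier runs and the new flask are calculated on assumed constants, and the scatter is random.)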